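## Retrosynthetic overview

1. Target 20 ⇒ open-chain, unprotected 3-amino-5-hydroxyphenyl seco-acid 16. In one flask the aminophenol is oxidised to the 2-aminobenzoquinone, the diketone carbon C8 adds to the quinone, and loss of the benzylic hydroxyl aromatises the new ring. This benzo ring is the only ring made and it is made last; the quinone ring is the benzene ring of aldehyde 14 (the order of events of the AHBA-primed polyketide pathway).
2. 16 ⇒ nitro compound 15 ⇒ β-diketone 13 + 3-hydroxy-5-nitrobenzaldehyde 14 (dianion aldol, C10–C11).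
3. 13 ⇒ methyl enone acid 11 + Weinreb amide 12 (C8–C9); 11 ⇒ aldehyde 8 + ylide 7 (E-C5=C6).
4. All-syn C2–C4 triad ⇒ Evans syn aldol of imide 4 with Roche-ester-derived aldehyde 3 (C2–C3).

Assumption: 7 and 14 are taken as catalogue items, and C10/C11 of 15–19 are carried as a diastereomer mixture because step 10 destroys both centres.

## Route

Step 1
Reactants: 1 methyl (R)-3-hydroxy-2-methylpropanoate
Product: 2 methyl (R)-3-(tert-butyldimethylsilyloxy)-2-methylpropanoate
Conditions: TBSCl, imidazole, CH2Cl2, 0 °C to rt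
Reagents that add atoms: tert-butyldimethylsilyl chloride, CC(C)(C)[Si](C)(C)Cl
Why: Standard imidazole-mediated silylation of the primary alcohol; the stereocentre (future C4) is untouched.

Step 2
Reactants: 2 methyl (R)-3-(tert-butyldimethylsilyloxy)-2-methylpropanoate
Product: 3 (R)-3-(tert-butyldimethylsilyloxy)-2-methylpropanal
Conditions: DIBAL-H (1.05 equiv), CH2Cl2, −78 °C; MeOH, aq. Rochelle salt; used crude
Reagents that add atoms: none
Why: Low-temperature DIBAL-H half-reduction stops at the aluminium hemiacetal, and the α-methyl aldehyde keeps its configuration when used without chromatography.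

Step 3
Reactants: 3 (R)-3-(tert-butyldimethylsilyloxy)-2-methylpropanal; 4 (R)-4-benzyl-3-propionyloxazolidin-2-one
Product: 5 (R)-4-benzyl-3-[(2R,3S,4R)-5-(tert-butyldimethylsilyloxy)-3-hydroxy-2,4-dimethylpentanoyl]oxazolidin-2-one
Conditions: 4, Bu2BOTf, Et3N, CH2Cl2, −78 to 0 °C; then 3, −78 to 0 °C; pH 7 buffer, MeOH, 30% H2O2, 0 °C
Reagents that add atoms: none
Why: Evans syn aldol through the Z-boron enolate and a Zimmerman–Traxler chair, in which the (R)-benzyl auxiliary sets C2 (R) and C3 (S) and overrides the small opposing facial bias of the aldehyde, whose (R) centre becomes C4, giving the all-syn triad.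

Step 4
Reactants: 5 (R)-4-benzyl-3-[(2R,3S,4R)-5-(tert-butyldimethylsilyloxy)-3-hydroxy-2,4-dimethylpentanoyl]oxazolidin-2-one
Product: 6 (R)-4-benzyl-3-[(2R,3S,4R)-3,5-dihydroxy-2,4-dimethylpentanoyl]oxazolidin-2-one
Conditions: HF·pyridine, pyridine, THF, 0 °C to rt; used crude
Reagents that add atoms: none
Why: Buffered fluoride desilylation is mildly acidic, so the δ-hydroxy imide does not lactonise as it would under base, provided it is carried on at once.

Step 5
Reactants: 6 (R)-4-benzyl-3-[(2R,3S,4R)-3,5-dihydroxy-2,4-dimethylpentanoyl]oxazolidin-2-one; 7 3-(triphenylphosphoranylidene)butan-2-one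
Product: 9 (R)-4-benzyl-3-[(2R,3S,4R,5E)-3-hydroxy-2,4,6-trimethyl-7-oxooct-5-enoyl]oxazolidin-2-one, via β-hydroxy aldehyde 8 (not isolated)
Conditions: TEMPO (10 mol%), PhI(OAc)2 (1.1 equiv), CH2Cl2, rt; then 7 (3 equiv), 40 °C
Reagents that add atoms: none
Why: TEMPO/PhI(OAc)2 oxidises only the primary alcohol and the stabilised ylide traps the sensitive β-hydroxy aldehyde in the same pot (tandem oxidation–Wittig), giving the trisubstituted E-enone (expected >95:5) without epimerising C4.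

Step 6
Reactants: 9 (R)-4-benzyl-3-[(2R,3S,4R,5E)-3-hydroxy-2,4,6-trimethyl-7-oxooct-5-enoyl]oxazolidin-2-one
Product: 11 (2R,3S,4R,5E)-3-hydroxy-2,4,6-trimethyl-7-oxooct-5-enoic acid, via peroxy acid 10 (not isolated)
Conditions: LiOH, 30% H2O2, THF/H2O 3:1, 0 °C, 1 h; aq. Na2SO3; 1 M HCl to pH 3
Reagents that add atoms: hydrogen peroxide (as LiOOH), OO
Why: Evans LiOOH cleavage attacks the exocyclic imide carbonyl far faster than Weitz–Scheffer epoxidation of the hindered α-methyl enone, and sulfite reduces the peracid to the acid without touching C2.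

Step 7
Reactants: 11 (2R,3S,4R,5E)-3-hydroxy-2,4,6-trimethyl-7-oxooct-5-enoic acid; 12 N-methoxy-N-methylpropanamide
Product: 13 (2R,3S,4R,5E)-3-hydroxy-2,4,6-trimethyl-7,9-dioxoundec-5-enoic acid
Conditions: LiHMDS (3.3 equiv), THF, −78 °C; then 12 (1.5 equiv), −78 to 0 °C; 1 M HCl to pH 3
Reagents that add atoms: none
Why: Crossed-Claisen acylation in which the kinetic α′-lithium enolate of the methyl ketone adds to the Weinreb amide to give a stable chelate that the alkoxide and carboxylate cannot acylate, while the lithium carboxylate shields C2–H from the amide base.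

Step 8
Reactants: 13 (2R,3S,4R,5E)-3-hydroxy-2,4,6-trimethyl-7,9-dioxoundec-5-enoic acid; 14 3-hydroxy-5-nitrobenzaldehyde
Product: 15 (2R,3S,4R,5E)-3,11-dihydroxy-11-(3-hydroxy-5-nitrophenyl)-2,4,6,10-tetramethyl-7,9-dioxoundec-5-enoic acid (C10/C11 diastereomer mixture)
Conditions: 13, LDA (4.1 equiv), THF/DMPU, −78 to −30 °C; then 14 pre-treated with LiHMDS (1.0 equiv), −78 °C; AcOH quench at −78 °C
Reagents that add atoms: none
Why: Hauser–Weiler dianion aldol, in which the second deprotonation of the diketone can only occur at the terminal α-carbon C10 and this more basic carbanion adds to the aldehyde; the two new centres are not controlled because step 10 removes both.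

Step 9
Reactants: 15 (2R,3S,4R,5E)-3,11-dihydroxy-11-(3-hydroxy-5-nitrophenyl)-2,4,6,10-tetramethyl-7,9-dioxoundec-5-enoic acid
Product: 16 (2R,3S,4R,5E)-11-(3-amino-5-hydroxyphenyl)-3,11-dihydroxy-2,4,6,10-tetramethyl-7,9-dioxoundec-5-enoic acid
Conditions: H2 (1 atm), 5% Pt(S)/C, EtOAc/MeOH, rt; filter, concentrate cold, use at once
Reagents that add atoms: none
Why: Catalytic nitro reduction over sulfided platinum is chemoselective and neutral, leaving the conjugated enone, the benzylic alcohol and the acid-sensitive δ-hydroxy-β-diketone intact.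

Step 10
Reactants: 16 (2R,3S,4R,5E)-11-(3-amino-5-hydroxyphenyl)-3,11-dihydroxy-2,4,6,10-tetramethyl-7,9-dioxoundec-5-enoic acid
Product: 20 (2R,3S,4R,5E)-7-(6-amino-2-hydroxy-3-methyl-5,8-dioxo-5,8-dihydronaphthalen-1-yl)-3-hydroxy-2,4,6-trimethyl-7-oxohept-5-enoic acid, via aminoquinone 17 (not isolated), via cyclised hydroquinone 18 (not isolated), via hydroxy trione 19 (not isolated)
Conditions: (KO3S)2NO (4.5 equiv), KH2PO4/Na2HPO4 buffer pH 7, acetone/H2O, 0 °C to rt, high dilution; then AcOH to pH 4, rt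
Reagents that add atoms: potassium nitrosodisulfonate (Fremy's salt), [K+].[K+].[O]N(S(=O)(=O)[O-])S(=O)(=O)[O-]
Why: Proposed new method: Fremy's radical abstracts the phenol O–H (weaker than the aniline N–H) and oxygenates the free para position (Teuber oxidation, precedented for 3-acylaminophenols) to give 2-aminoquinone 17, whose carbonyl next to the side chain is not deactivated by the amine and so activates the adjacent ring CH for 6-membered Michael addition of the diketone C8 enol (precedent: 1,3-dicarbonyl additions to quinones); excess oxidant re-oxidises hydroquinone 18 to 19, and E1cB loss of the benzylic β-hydroxyl followed by enolisation aromatises the new ring, with no triad centre involved.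

## Compound list

1 | methyl (R)-3-hydroxy-2-methylpropanoate | COC(=O)[C@H](C)CO | starting material
2 | methyl (R)-3-(tert-butyldimethylsilyloxy)-2-methylpropanoate | COC(=O)[C@H](C)CO[Si](C)(C)C(C)(C)C | intermediate
3 | (R)-3-(tert-butyldimethylsilyloxy)-2-methylpropanal | O=C[C@H](C)CO[Si](C)(C)C(C)(C)C | intermediate
4 | (R)-4-benzyl-3-propionyloxazolidin-2-one | CCC(=O)N1[C@H](Cc2ccccc2)COC1=O | starting material
5 | (R)-4-benzyl-3-[(2R,3S,4R)-5-(tert-butyldimethylsilyloxy)-3-hydroxy-2,4-dimethylpentanoyl]oxazolidin-2-one | CC(C)(C)[Si](C)(C)OC[C@@H](C)[C@H](O)[C@@H](C)C(=O)N1[C@H](Cc2ccccc2)COC1=O | intermediate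
6 | (R)-4-benzyl-3-[(2R,3S,4R)-3,5-dihydroxy-2,4-dimethylpentanoyl]oxazolidin-2-one | OC[C@@H](C)[C@H](O)[C@@H](C)C(=O)N1[C@H](Cc2ccccc2)COC1=O | intermediate
7 | 3-(triphenylphosphoranylidene)butan-2-one | CC(=O)C(C)=P(c1ccccc1)(c1ccccc1)c1ccccc1 | starting material
8 | (R)-4-benzyl-3-[(2R,3S,4S)-3-hydroxy-2,4-dimethyl-5-oxopentanoyl]oxazolidin-2-one (same geometry as 6; the C4 descriptor changes by CIP priority only) | O=C[C@@H](C)[C@H](O)[C@@H](C)C(=O)N1[C@H](Cc2ccccc2)COC1=O | intermediate (not isolated)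
9 | (R)-4-benzyl-3-[(2R,3S,4R,5E)-3-hydroxy-2,4,6-trimethyl-7-oxooct-5-enoyl]oxazolidin-2-one | CC(=O)/C(C)=C/[C@@H](C)[C@H](O)[C@@H](C)C(=O)N1[C@H](Cc2ccccc2)COC1=O | intermediate
10 | (2R,3S,4R,5E)-3-hydroxy-2,4,6-trimethyl-7-oxooct-5-eneperoxoic acid | CC(=O)/C(C)=C/[C@@H](C)[C@H](O)[C@@H](C)C(=O)OO | intermediate (not isolated)
11 | (2R,3S,4R,5E)-3-hydroxy-2,4,6-trimethyl-7-oxooct-5-enoic acid | CC(=O)/C(C)=C/[C@@H](C)[C@H](O)[C@@H](C)C(=O)O | intermediate
12 | N-methoxy-N-methylpropanamide | CCC(=O)N(C)OC | starting material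
13 | (2R,3S,4R,5E)-3-hydroxy-2,4,6-trimethyl-7,9-dioxoundec-5-enoic acid | CCC(=O)CC(=O)/C(C)=C/[C@@H](C)[C@H](O)[C@@H](C)C(=O)O | intermediate
14 | 3-hydroxy-5-nitrobenzaldehyde | O=Cc1cc(O)cc([N+](=O)[O-])c1 | starting material
15 | (2R,3S,4R,5E)-3,11-dihydroxy-11-(3-hydroxy-5-nitrophenyl)-2,4,6,10-tetramethyl-7,9-dioxoundec-5-enoic acid (C10/C11 mixture) | O=[N+]([O-])c1cc(O)cc(c1)C(O)C(C)C(=O)CC(=O)/C(C)=C/[C@@H](C)[C@H](O)[C@@H](C)C(=O)O | intermediate
16 | (2R,3S,4R,5E)-11-(3-amino-5-hydroxyphenyl)-3,11-dihydroxy-2,4,6,10-tetramethyl-7,9-dioxoundec-5-enoic acid (C10/C11 mixture) | Nc1cc(O)cc(c1)C(O)C(C)C(=O)CC(=O)/C(C)=C/[C@@H](C)[C@H](O)[C@@H](C)C(=O)O | intermediate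
17 | (2R,3S,4R,5E)-11-(5-amino-3,6-dioxocyclohexa-1,4-dien-1-yl)-3,11-dihydroxy-2,4,6,10-tetramethyl-7,9-dioxoundec-5-enoic acid | NC1=CC(=O)C=C(C1=O)C(O)C(C)C(=O)CC(=O)/C(C)=C/[C@@H](C)[C@H](O)[C@@H](C)C(=O)O | intermediate (not isolated)
18 | (2R,3S,4R,5E)-7-(6-amino-4,5,8-trihydroxy-3-methyl-2-oxo-1,2,3,4-tetrahydronaphthalen-1-yl)-3-hydroxy-2,4,6-trimethyl-7-oxohept-5-enoic acid | Nc1cc(O)c2c(c1O)C(O)C(C)C(=O)C2C(=O)/C(C)=C/[C@@H](C)[C@H](O)[C@@H](C)C(=O)O | intermediate (not isolated)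
19 | (2R,3S,4R,5E)-7-(6-amino-4-hydroxy-3-methyl-2,5,8-trioxo-1,2,3,4,5,8-hexahydronaphthalen-1-yl)-3-hydroxy-2,4,6-trimethyl-7-oxohept-5-enoic acid | NC1=CC(=O)C2=C(C1=O)C(O)C(C)C(=O)C2C(=O)/C(C)=C/[C@@H](C)[C@H](O)[C@@H](C)C(=O)O | intermediate (not isolated)
20 | (2R,3S,4R,5E)-7-(6-amino-2-hydroxy-3-methyl-5,8-dioxo-5,8-dihydronaphthalen-1-yl)-3-hydroxy-2,4,6-trimethyl-7-oxohept-5-enoic acid | C/C(=C\[C@@H](C)[C@H](O)[C@@H](C)C(=O)O)C(=O)c1c(O)c(C)cc2c1C(=O)C=C(N)C2=O | target

## Step count and risks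

Total steps: 10. Longest linear sequence: 10 (1 → 20); 4, 7, 12 and 14 are bought.

**Step 10** is the most likely to fail. The free aniline may be oxidised in competition with the phenol, the amine of one molecule may add to the quinone of another, and the hydroquinone hydroxyl of 18 may close onto the C7 ketone (furan-type) before re-oxidation. The fallback sets out from 16 and returns at 20, and makes the sequence stepwise on a nitrogen-protected substrate. Boc2O in THF/H2O acylates only the aniline to give the N-Boc aminophenol seco-acid F6. Fremy's salt then gives the isolable open-chain 2-(Boc-amino)benzoquinone F7. Et3N followed by air effects Michael closure, dehydration and re-oxidation to the N-Boc naphthoquinone F8, and TFA in CH2Cl2 releases 20.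

**Step 8** is second. It needs a tetra-lithiated substrate, and the dianion may transfer an electron to the nitroarene instead of adding to the aldehyde. The fallback sets out from 11 (with 12 and 14), returns at 15 and bypasses 13; it replaces the dianion aldol by a convergent acylation. The lithium enolate of 12 is added to the lithium phenoxide of 14 to give the β-hydroxy Weinreb amide F3. TBSOTf/2,6-lutidine gives the bis-silyl ether F4. The tri-lithio enolate of 11 (LiHMDS, as in step 7) is acylated by F4 to give the bis-silylated diketone F5, and TBAF buffered with AcOH gives 15.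

**Step 7** is third. A poorly soluble tri-lithio species must be acylated by a weak acyl donor, with possible competing γ-deprotonation. The fallback sets out from 7 (with 12) and returns at 13; it builds the diketone on the ylide before the olefination. The ylide anion of 7 (LDA, THF, −78 °C, deprotonation at the acetyl methyl) is acylated with 12 to give the diketo-ylide F1. F1 replaces 7 in the one-pot oxidation/Wittig of 6 (via 8) to give the diketo-enone imide F2. LiOH/H2O2 cleavage, with the diketone protected as its enolate, gives 13.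

## Further compounds

F1 | step 7 | 2-(triphenylphosphoranylidene)heptane-3,5-dione | CCC(=O)CC(=O)C(C)=P(c1ccccc1)(c1ccccc1)c1ccccc1
F2 | step 7 | (R)-4-benzyl-3-[(2R,3S,4R,5E)-3-hydroxy-2,4,6-trimethyl-7,9-dioxoundec-5-enoyl]oxazolidin-2-one | CCC(=O)CC(=O)/C(C)=C/[C@@H](C)[C@H](O)[C@@H](C)C(=O)N1[C@H](Cc2ccccc2)COC1=O
F3 | step 8 | 3-hydroxy-3-(3-hydroxy-5-nitrophenyl)-N-methoxy-N,2-dimethylpropanamide (diastereomer mixture) | CON(C)C(=O)C(C)C(O)c1cc(O)cc([N+](=O)[O-])c1
F4 | step 8 | 3-(tert-butyldimethylsilyloxy)-3-[3-(tert-butyldimethylsilyloxy)-5-nitrophenyl]-N-methoxy-N,2-dimethylpropanamide | CON(C)C(=O)C(C)C(O[Si](C)(C)C(C)(C)C)c1cc(O[Si](C)(C)C(C)(C)C)cc([N+](=O)[O-])c1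
F5 | step 8 | (2R,3S,4R,5E)-11-(tert-butyldimethylsilyloxy)-11-[3-(tert-butyldimethylsilyloxy)-5-nitrophenyl]-3-hydroxy-2,4,6,10-tetramethyl-7,9-dioxoundec-5-enoic acid | CC(C)(C)[Si](C)(C)Oc1cc(cc([N+](=O)[O-])c1)C(O[Si](C)(C)C(C)(C)C)C(C)C(=O)CC(=O)/C(C)=C/[C@@H](C)[C@H](O)[C@@H](C)C(=O)O
F6 | step 10 | (2R,3S,4R,5E)-11-[3-(tert-butoxycarbonylamino)-5-hydroxyphenyl]-3,11-dihydroxy-2,4,6,10-tetramethyl-7,9-dioxoundec-5-enoic acid | CC(C)(C)OC(=O)Nc1cc(O)cc(c1)C(O)C(C)C(=O)CC(=O)/C(C)=C/[C@@H](C)[C@H](O)[C@@H](C)C(=O)O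
F7 | step 10 | (2R,3S,4R,5E)-11-[5-(tert-butoxycarbonylamino)-3,6-dioxocyclohexa-1,4-dien-1-yl]-3,11-dihydroxy-2,4,6,10-tetramethyl-7,9-dioxoundec-5-enoic acid | CC(C)(C)OC(=O)NC1=CC(=O)C=C(C1=O)C(O)C(C)C(=O)CC(=O)/C(C)=C/[C@@H](C)[C@H](O)[C@@H](C)C(=O)O
F8 | step 10 | (2R,3S,4R,5E)-7-[6-(tert-butoxycarbonylamino)-2-hydroxy-3-methyl-5,8-dioxo-5,8-dihydronaphthalen-1-yl]-3-hydroxy-2,4,6-trimethyl-7-oxohept-5-enoic acid | C/C(=C\[C@@H](C)[C@H](O)[C@@H](C)C(=O)O)C(=O)c1c(O)c(C)cc2c1C(=O)C=C(NC(=O)OC(C)(C)C)C2=O
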